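The runs were generated by integration on assumed constants, and the scatter is random.

Watch the coupling partner. With 0.480 M of it against 0.600 M of starting material in the alpha, theta and eta flasks, it is the limiting reagent, and the charge allows target of 80.0% of the starting material.

| flask | starting material | coupling partner | free catalyst | time |
|---|---|---|---|---|
| alpha | 0.600 M | 0.480 M | 0.0180 M |  |
| beta | 0.300 M | 0.180 M | 0.0180 M |  |
| theta | 0.600 M | 0.480 M | 0.0270 M |  |
| gamma | 0.300 M | 0.480 M | 0.0180 M |  |
| eta | 0.600 M | 0.480 M | 0.0370 M | 160 min |

| run | time / min | [target] / M |
|---|---|---|
| alpha run | 6.4 | 0.0243 |
| alpha run | 11 | 0.0451 |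
| alpha run | 19 | 0.0784 |
| alpha run | 32 | 0.1216 |
| alpha run | 55 | 0.1930 |
| alpha run | 94 | 0.2732 |
| alpha run | 160 | 0.3238 |
| beta run | 6.4 | 0.0126 |
| beta run | 11 | 0.0206 |
| beta run | 19 | 0.0349 |
| beta run | 32 | 0.0584 |
| beta run | 55 | 0.0899 |
| beta run | 94 | 0.1214 |
| beta run | 160 | 0.1343 |
| theta run | 6.4 | 0.0401 |
| theta run | 11 | 0.0691 |
| theta run | 19 | 0.1130 |
| theta run | 32 | 0.1747 |
| theta run | 55 | 0.2577 |
| theta run | 94 | 0.3373 |
| theta run | 160 | 0.3615 |
| gamma run | 6.4 | 0.0131 |
| gamma run | 11 | 0.0261 |
| gamma run | 19 | 0.0471 |
| gamma run | 32 | 0.0696 |
| gamma run | 55 | 0.1073 |
| gamma run | 94 | 0.1516 |
| gamma run | 160 | 0.2002 |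

(readings scatter by 0.002 M)

* the exponent of [coupling partner] in the starting rate at the charge of the alpha run (at the point where two percent of the starting material have become target)
* the exponent of [free catalyst] in the starting rate at the charge of the alpha run (at the point where two percent of the starting material have become target)
* target in the eta run at 160 min, as a share of the starting material charged

- Overall: starting material + coupling partner -> target, with free catalyst as catalyst.
- Constant volume, constant temperature.
- An order is taken over about fifteen percent of the charge, up and down.

I set the last readings of the alpha and theta runs side by side, since these two runs share one charge and differ in free catalyst. The theta run ends at 0.3615 M, so its lost share, the part of the coupling partner charged that does not stand as target at the last reading, is 24.7%, while the alpha run ends with a lost share of 32.5%. Theta also starts faster than alpha, with 0.0401 M against 0.0243 M at the first reading, so I treat the ending as a race that catalyst helps target to win.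

In logarithms, the catalyst step from alpha to theta is 0.176 and the fall in lost share is 0.119, which gives a slope of 0.681 at this charge. That slope may read steep, because the alpha run still gains 0.0506 M over its last interval, against 0.0242 M for theta.

The eta run has the same charge with 0.0370 M of free catalyst, a further step of 0.137. I take it as near its end at 160 min, and the slope then puts its lost share at 19.9%, which is target of 64.1% of the starting material.

The forecast gives 0.2 for the order in coupling partner, 1.1 for the order in free catalyst and 62.5% for the eta run, on the ground that “more catalyst competes slightly better”. My figure stands above its central value and inside its range.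

The simulation gives 0.25 for the order in coupling partner, 0.98 for the order in free catalyst and 63.8% for the eta run, so the lost share of the eta run at 160 min is 20.3%, down from 24.7% at the last reading of the theta run and beside my 19.9%.

    free catalyst + starting material → loaded catalyst + by-product (0.5742 M⁻¹ min⁻¹)
    loaded catalyst + coupling partner → target + free catalyst (2.598 M⁻¹ min⁻¹)
    coupling partner → lost reagent (0.004326 min⁻¹)
    target + coupling partner → side product (0.006780 M⁻¹ min⁻¹)

Target in the eta run is held down by the decay of coupling partner to lost reagent. The eta run without that step reaches 72.2% of the starting material at 160 min, which is 8.4 percentage points higher, and its lost share falls to 9.79%, half of 20.3%.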